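The constants are made up.

**Slowing loss.** The step to D.E is not slow as charged: by that step, with the other concentrations as charged, E in maple has a half-life of 4.4 min, short against the 25 min run. At any moment the loss of E is pseudo-first-order, with the constant of the step times c_D as its rate constant, and c_D changes along the run, so the useful clock is the time integral of c_D.

| flask | X | D | time | remark |
|---|---|---|---|---|
| maple | 0.050 M | 0.950 equiv | 25 min | everything together at the start |
| cedar | 0.050 M | 0.950 equiv (fed, over 10 min) | 25 min | all else is in the flask from the start; the feed brings no volume worth counting |
| alder | 0.050 M (fed, over 10 min) | 0.950 equiv | 25 min | all else is in the flask from the start; the feed brings no volume worth counting |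

    D + G → E + J (k1 = 0.017 /M/s)
    D + E → D.E (k2 = 0.055 /M/s)
    X + D → G + J (k3 = 0.061 /M/s)
    2 D → D2 (k4 = 0.093 /M/s)

- for a step with 2 of a species take k times the square, and two of it per event
- run time (maple): 25 min

* the flask with the highest share of E in E plus D.E ("all alike" if they lie within 1.5 percentage points) (maple / cedar / alder / all alike)
* share of E in E plus D.E at the end, maple
* share of E in E plus D.E at the end, cedar
* share of E in E plus D.E at the end, alder

**The rule.** On that clock X falls exponentially and D falls through linear terms, which integrate in closed form up to c_D = 0. Neglecting the D taken by G, maple reaches 0.476, in units of the rate constant of the step to D.E. That product of constant and integral is the exposure number N. E comes from G, and G grows with exposure, so replacing the curve by its mean gives the average E a third of N. The share is then the inverse of one plus that third, 86.3% for maple.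

**Feeding D.** In cedar the feed balances against X and dimerisation at c_D near 0.0140 M. With the tail after the feed, N comes to 0.645, larger than maple's. The hand share is 82.3%.

**Feeding X.** The first half-life of D under dimerisation, counted by itself, is 1.89 min, shorter than the 10 min feed. Late X therefore finds c_D fallen. The rule assumes X present from the start, so it gives alder a direction, upward from maple, but no number.

**The forecast.** It names alder, with maple 86.2%, cedar 81.8% and alder 88%, on the grounds that in alder “G forms late, so E is young”. Its cedar lies slightly below the hand figure.

**The result.** The flask gives maple 86.2%, cedar 82.2% and alder 88.9%, so alder stands highest.

**Cheapest route.** The step to D2 has the largest single effect on the gap between alder and cedar, which is 6.7 percentage points with that step and −4.7 points without it. In a flask that holds its X from the start, N can also be read from the X left. The neighbour of cedar with 0.570 equiv of D keeps 65.0% of its X, so its N is 0.389, below maple's 0.476. The rule gives 88.5%, and that flask stands at 87.7%.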